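**Locants and faces used throughout.** Ring A: C1 (gem-diprenyl), C2 (C=O), C3 (spiro), C4 (C=O), C5 (isobutyryl-bearing), C6 (enol). Ring B: C3, C8, C9, C10, C11 (methyl carbinol), C12. Ring C: C9, C10, C13, C14, C15 (methyl carbinol). α is the face of ring B that carries the C11 oxygen, β the opposite face.

## Analysis of the target

Target 28 is a spirocyclic acylphloroglucinol-type β-triketone. Ring A (a cyclohexane-1,3,5-trione drawn as its C6 enol, with a C5 isobutyryl group and a gem-diprenylated C1) shares the quaternary carbon C3 with cyclohexane ring B, which is trans-fused through C9–C10 to cyclopentane ring C. There are five stereocentres: C3, C9, C10, C11 and C15. H9 is α and H10 β; the C11 hydroxyl is α and axial, anti to H10 and syn-axial to the C2 carbonyl branch on C3; the C15 hydroxyl is β, cis to C8. C3 is stereogenic only because the two acyl arms of ring A differ (C2 lies next to C1, C4 next to C5), so it has to be set by telling apart two carboxyl groups on one carbon. The sensitive functions are the enolised triketone (acidic, chelating, open to O-alkylation and retro-Claisen cleavage), two tertiary alcohols that ionise in strong acid, and two prenyl alkenes that forbid late ozonolysis. The difficulty lies in the contiguous centres C11–C10–C9 and the C15 carbinol on a trans-fused bicycle, together with a spiro centre that only the C11 oxygen can reach. The plan rests on one feature: rings B and C share the C9–C10 bond, this bond is flanked by the oxygenated quaternary carbons C11 and C15, and C3 carries two acyl groups. A C15 carbinol next to the ring fusion is the oxidation product of an exocyclic methylene, which is what a substituted trimethylenemethane unit leaves behind; with C3 as a malonate carbon, a three-carbon donor anchored at C9 and a C10=C13 acceptor on the C11 arm can close both rings together.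

## Retrosynthetic reasoning

**28 ⇒ 26.** The two bonds from C1 to the prenyl groups are cut first. C1 is the only ring A carbon of 26 that is enolisable and unsubstituted, so a double C-alkylation needs no regiocontrol. Leaving the two trisubstituted alkenes to the end keeps them away from the ozonolyses, the strong acid and the dissolving-metal step.

**26 ⇒ 23 + 24.** Ring A is opened at C1–C2 and C4–C5. This returns diketone 24 as a 1,5-dinucleophile and a C3 that carries two different carboxyl groups: a lactone carbonyl (future C2) and a methyl ester (future C4). Cutting here, and not at a bond to C3, keeps the quaternary carbon intact and reduces the spiro problem to the question of which carboxyl is which. Forward, the terminal carbanion must open the lactone and the central carbanion must then close onto the ester.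

**23 ⇒ 22 ⇒ 21.** The C15–CH3 bond is cut to give ketone 22, and the methyl ester is traced to acid 21. The methyl group is added only after the lactone exists, so that no tertiary C15 alcohol has to meet the acid of the next disconnection. The addition has to come from the α face of the carbonyl.

**21 ⇒ 19.** The lactone C–O bond between the C11 oxygen and C2 is cut. C3 then carries two identical esters and stops being a stereocentre. In the chair of ring B the C11 oxygen is axial and only the α ester is 1,3-diaxial to it, so the forward lactonisation chooses between the esters by geometry alone and sets the spiro centre.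

**19 ⇒ 17 ⇒ 16.** These are functional-group changes only. The C15 ketone comes from an exocyclic methylene and the C13 hydrogen from a sulfone; both are the marks that a trimethylenemethane cycloaddition to a vinyl sulfone leaves.

**16 ⇒ 15.** The C9–C10 and C13–C14 bonds are cut together. Rings B and C open to an acyclic malonate with a 2-(silylmethyl)allyl carbonate arm on C8 and a vinyl sulfone arm on C12. These bonds are chosen because C9–C10 is common to both rings and C13–C14 lies between two unfunctionalised carbons, so nothing has to be removed except the sulfone. Two rings and two stereocentres disappear, and C11 is left as the only stereocentre. Forward, C9 must add to C10 and C13 must close on C14, with a trans ring fusion and H10 anti to the C11 oxygen.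

**15 ⇒ 14 ⇒ 12 + 13.** The carbonate is traced to alcohol 14, and the C9–C15 bond is cut to aldehyde 12 and vinyl bromide 13. The C9 configuration is irrelevant because ionisation erases it. The forward addition must leave the vinyl sulfone alone, which calls for a chemoselective organochromium coupling.

**12 ⇒ 10 ⇒ 8 + 9.** The C9 aldehyde is an oxidatively cleaved allyl group (10), and the C10=C13 double bond is cut to aldehyde 8 and phosphonate 9. The sulfone is installed before the allylsilane so that no protecting-group chemistry has to be done on the acid- and oxidant-sensitive silylmethylallyl unit.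

**8 ⇒ 5 ⇒ 2 + 3.** After the oxidation state at C10 is adjusted (8 ⇐ 7 ⇐ 6 ⇐ 5), the C3–C8 and C3–C12 bonds are cut. C3 is malonate 3, C8–C9 an allyl electrophile, and C12–C11–C10 epoxide 2. Opening the epoxide at its CH2 terminus does not touch C11. Tert-butyl esters are chosen because they resist attack by the neighbouring alkoxides, and the allyl group is added second, in the same flask, so that the tertiary alkoxide is never present without an acidic malonate C–H to quench it.

**2 ⇒ 1.** The chiral-pool alcohol 1 is protected; its stereocentre becomes C11.

## Alternatives that were turned down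

**Alternative 1:** Disconnection at C8–C9 and C10–C11, with ring C as a preformed cyclopentene. In the forward step the silylmethyl radical from (S)-(bromomethyl)dimethyl[(1-methylcyclopent-2-en-1-yl)oxy]silane A1 closes 5-exo onto C9. The C10 radical is then trapped on the face away from the new ring by a tert-alkyl isocyanide, which fragments to the nitrile of the cis-fused oxasilolane A2.
- For: the tether delivers C8 cis to the C15 oxygen and the trapping is trans, so C15, C9 and C10 emerge in the target's relative configuration from one carbinol. On the C15 centre this is stronger than the chosen route, which sets C15 late by reagent approach.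
- Against: only ring C and two bonds result. Ring B, C3 and its two bonds are still to be made, and the C11 carbinol would have to come from the nitrile by two successive carbon additions under acyclic stereocontrol. An enantioenriched tertiary allylic alcohol is needed, and the bimolecular trapping competes with simple reduction of the C10 radical.
- Comparison: the chosen strategy closes both rings in one step, takes C11 from the chiral pool, and already has C3 in place as a malonate for ring A.

**Alternative 2:** Disconnection at C1–C2 and C4–C5. The dianion of dione 24 opens the bridged lactone methyl ester A3 (identical with 23) at its carbonyl, and the resulting triketone anion acylates itself on the ester to give the des-prenyl spiro triketone A4 (identical with 26).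
- For: it is convergent, the lactone stores the C3 configuration, and the whole triketone is built in one operation. Nothing in the chosen plan does ring A better, and the step is adopted as step 16.
- Against: as the defining step it leaves open how rings B and C and the four stereocentres of A3 are made, which is where the difficulty lies. It also depends on the dianion preferring the lactone over the ester.
- Comparison: equal on ring A; the chosen strategy adds the answer for the bicyclic core.

Key step: step 10

Assumption: 28 is treated as one compound with its keto–enol tautomers (drawn as the C6 enol); centres carried as mixtures (C9 in 14 and 15, C13 in 16, the ozonide carbons in 11 and 18, C1 in 27) are erased or removed later.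

## Route

Step 1
Reactants: 1 (S)-2-methylglycidol
Product: 2 (R)-2-[(4-methoxybenzyloxy)methyl]-2-methyloxirane
Conditions: NaH, 4-methoxybenzyl chloride, Bu4NI (cat.), THF/DMF, 0 °C to rt
Reagents that add atoms: 4-methoxybenzyl chloride, COc1ccc(CCl)cc1
Why: Williamson etherification of the primary alkoxide; the stereocentre is not touched (the descriptor changes only through the priorities), and a Payne rearrangement of the alkoxide of 1 would be degenerate and return the same enantiomer.

Step 2
Reactants: 2 (R)-2-[(4-methoxybenzyloxy)methyl]-2-methyloxirane; 3 di-tert-butyl malonate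
Product: 5 di-tert-butyl 2-allyl-2-[(2R)-2-hydroxy-3-(4-methoxybenzyloxy)-2-methylpropyl]malonate, via sodium enolate 4 (not isolated)
Conditions: 3, NaH, DMF, 0 °C to rt; 2, 65 °C; then allyl bromide, 0 °C to rt
Reagents that add atoms: allyl bromide, C=CCBr
Why: The malonate anion opens the epoxide by SN2 attack at its CH2 terminus (C3–C12) without touching C11. The tertiary alkoxide is quenched at once by the malonate C–H to give the stabilised enolate 4, which cannot lactonise onto the tert-butyl esters and is C-allylated in the same flask (C3–C8).

Step 3
Reactants: 5 di-tert-butyl 2-allyl-2-[(2R)-2-hydroxy-3-(4-methoxybenzyloxy)-2-methylpropyl]malonate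
Product: 6 di-tert-butyl 2-allyl-2-[(2R)-3-(4-methoxybenzyloxy)-2-methyl-2-(triethylsilyloxy)propyl]malonate
Conditions: TESOTf, 2,6-lutidine, CH2Cl2, −78 to 0 °C
Reagents that add atoms: triethylsilyl trifluoromethanesulfonate, CC[Si](CC)(CC)OS(=O)(=O)C(F)(F)F
Why: Silyl triflate silylation of a hindered tertiary alcohol; the low temperature spares the tert-butyl esters, and the silyl ether blocks lactonisation until step 13.

Step 4
Reactants: 6 di-tert-butyl 2-allyl-2-[(2R)-3-(4-methoxybenzyloxy)-2-methyl-2-(triethylsilyloxy)propyl]malonate
Product: 7 di-tert-butyl 2-allyl-2-[(2R)-3-hydroxy-2-methyl-2-(triethylsilyloxy)propyl]malonate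
Conditions: DDQ, CH2Cl2/pH 7 buffer, 0 °C to rt
Reagents that add atoms: none
Why: Oxidative cleavage of the 4-methoxybenzyl ether by benzylic hydride abstraction and hydrolysis; the terminal alkene, the tertiary silyl ether and the esters are inert, and 7 is oxidised without storage to avoid silyl migration.

Step 5
Reactants: 7 di-tert-butyl 2-allyl-2-[(2R)-3-hydroxy-2-methyl-2-(triethylsilyloxy)propyl]malonate
Product: 8 di-tert-butyl 2-allyl-2-[(2R)-2-methyl-3-oxo-2-(triethylsilyloxy)propyl]malonate
Conditions: Dess–Martin periodinane, NaHCO3, CH2Cl2, 0 °C to rt
Reagents that add atoms: none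
Why: Dess–Martin oxidation under buffered conditions; the aldehyde has no α-hydrogen, so C11 cannot epimerise.

Step 6
Reactants: 8 di-tert-butyl 2-allyl-2-[(2R)-2-methyl-3-oxo-2-(triethylsilyloxy)propyl]malonate; 9 diethyl (phenylsulfonylmethyl)phosphonate
Product: 10 di-tert-butyl 2-allyl-2-[(2R,3E)-2-methyl-4-(phenylsulfonyl)-2-(triethylsilyloxy)but-3-enyl]malonate
Conditions: 9, NaH, THF, 0 °C; then 8, 0 °C to rt
Reagents that add atoms: none
Why: Horner–Wadsworth–Emmons olefination with the sulfonyl-stabilised phosphonate anion, which is E-selective and gives the C10=C13 acceptor.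

Step 7
Reactants: 10 di-tert-butyl 2-allyl-2-[(2R,3E)-2-methyl-4-(phenylsulfonyl)-2-(triethylsilyloxy)but-3-enyl]malonate
Product: 12 di-tert-butyl 2-[(2R,3E)-2-methyl-4-(phenylsulfonyl)-2-(triethylsilyloxy)but-3-enyl]-2-(2-oxoethyl)malonate, via ozonide 11 (not isolated)
Conditions: O3 (1 equiv), CH2Cl2, −78 °C; PPh3, −78 °C to rt
Reagents that add atoms: ozone, [O-][O+]=O
Why: Ozonolysis with reductive work-up; electrophilic ozone takes the monosubstituted alkene and leaves the electron-poor vinyl sulfone.

Step 8
Reactants: 12 di-tert-butyl 2-[(2R,3E)-2-methyl-4-(phenylsulfonyl)-2-(triethylsilyloxy)but-3-enyl]-2-(2-oxoethyl)malonate; 13 2-bromoallyltrimethylsilane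
Product: 14 di-tert-butyl 2-[2-hydroxy-3-(trimethylsilylmethyl)but-3-enyl]-2-[(2R,3E)-2-methyl-4-(phenylsulfonyl)-2-(triethylsilyloxy)but-3-enyl]malonate (both C9 epimers)
Conditions: 13, CrCl2, NiCl2 (2 mol%), DMF, rt
Reagents that add atoms: none
Why: Nozaki–Hiyama–Kishi coupling: nickel inserts into the vinyl bromide and hands the vinyl group to chromium, and the vinylchromium adds only to the aldehyde (C9–C15), ignoring the vinyl sulfone and the esters. The C9 configuration is of no consequence.

Step 9
Reactants: 14 allylic alcohol (both C9 epimers)
Product: 15 di-tert-butyl 2-[2-(methoxycarbonyloxy)-3-(trimethylsilylmethyl)but-3-enyl]-2-[(2R,3E)-2-methyl-4-(phenylsulfonyl)-2-(triethylsilyloxy)but-3-enyl]malonate (both C9 epimers)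
Conditions: ClCO2Me, pyridine, DMAP (cat.), CH2Cl2, 0 °C
Reagents that add atoms: methyl chloroformate, COC(=O)Cl
Why: Acylation of the secondary allylic alcohol; the methyl carbonate is both the leaving group for ionisation and the internal source of the methoxide that removes silicon.

Step 10
Reactants: 15 silylmethylallyl carbonate / vinyl sulfone malonate
Product: 16 di-tert-butyl 4-methyl-1-methylidene-3-(phenylsulfonyl)-4-(triethylsilyloxy)octahydroindene-6,6-dicarboxylate (trans-fused, H9 α, H10 β, C11 methyl β, C11 silyloxy α, both C13 epimers)
Conditions: Pd(OAc)2 (10 mol%), P(OiPr)3 (60 mol%), THF, reflux, 0.01 M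
Reagents that add atoms: none
Why: Zerovalent palladium, formed in the flask from Pd(OAc)2 and the phosphite, ionises the allylic carbonate, and the methoxide set free by loss of CO2 removes the silyl group to give the zwitterionic trimethylenemethane–palladium complex, so both C9 epimers of 15 converge. Its tether-bearing terminus C9 adds to C10 of the (E)-vinyl sulfone in a 6-exo-trig conjugate addition that closes ring B. The α-sulfonyl carbanion at C13 then attacks the C14 terminus of the cationic π-allylpalladium unit in a 5-exo-tet-type allylic alkylation that closes ring C, leaves the C15 exocyclic methylene and returns the catalyst. The closest known reaction is the intramolecular palladium-catalysed trimethylenemethane (3+2) cycloaddition of carbinol-tethered 2-(silylmethyl)allyl esters to vinyl sulfones, which gives bicyclo[4.3.0]nonanes. C9 and C10 are set in the first bond formation through a chair of the forming ring B in which the allylpalladium unit on C9 and the sulfonylmethine carbon on C10 are both equatorial, which gives the trans fusion. Which of the two such chairs is used is decided by C11: the methyl group takes the equatorial site and the silyloxy group the axial one, because the axial site is syn to the axial tert-butyl ester on C3 and oxygen is the smaller partner; this puts H10 anti to the C11 oxygen. The step needs chemoselective ionisation (only the carbonate is allylic to an unhindered alkene), reaction through the substituted terminus (usual for alkyl-substituted complexes) and this facial selectivity, and high dilution keeps the reaction intramolecular.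

Step 11
Reactants: 16 sulfonyl cycloadduct
Product: 17 di-tert-butyl 4-methyl-1-methylidene-4-(triethylsilyloxy)octahydroindene-6,6-dicarboxylate (trans-fused, H9 α, H10 β, C11 methyl β, C11 silyloxy α)
Conditions: Na(Hg) (6% Na), Na2HPO4, MeOH/THF, −20 to 0 °C
Reagents that add atoms: none
Why: Reductive desulfonylation by electron transfer, C–S cleavage and protonation by methanol; it removes the stereorandom C13 centre, and the buffered medium spares the esters, the silyl ether and the alkene.

Step 12
Reactants: 17 methylidene diester
Product: 19 di-tert-butyl 4-methyl-1-oxo-4-(triethylsilyloxy)octahydroindene-6,6-dicarboxylate (C15 ketone, H9 α, H10 β), via ozonide 18 (not isolated)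
Conditions: O3, CH2Cl2, −78 °C; PPh3, −78 °C to rt
Reagents that add atoms: ozone, [O-][O+]=O
Why: Ozonolysis of the only alkene; the neutral reductive work-up keeps the C9 configuration next to the new ketone.

Step 13
Reactants: 19 C15 ketone diester
Product: 21 bridged lactone acid (γ-lactone from the C11 oxygen to the α carboxyl on C3, β carboxylic acid on C3, C15 ketone), via hydroxy diacid 20 (not isolated)
Conditions: TFA/CH2Cl2 (1:4), 0 °C to rt; concentrate; toluene, 40 °C
Reagents that add atoms: none
Why: Acidolysis removes the silyl ether and both tert-butyl groups. In the ring B chair only the α carboxyl is 1,3-diaxial to the axial C11 hydroxyl, so that pair alone closes the lactone (a 6-oxabicyclo[3.2.1]octan-7-one); this sets C3, with the lactone carbonyl as future C2 and the free β acid as future C4. The step is run at the ketone stage so that no tertiary C15 alcohol is present to ionise or compete.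

Step 14
Reactants: 21 bridged lactone acid
Product: 22 bridged lactone methyl ester (C15 ketone)
Conditions: TMSCHN2, toluene/MeOH, 0 °C
Reagents that add atoms: trimethylsilyldiazomethane, C[Si](C)(C)C=[N+]=[N-]
Why: O-methylation of the carboxylic acid by the diazo compound under neutral conditions; the ketone, the lactone and the C9 centre are untouched.

Step 15
Reactants: 22 bridged lactone methyl ester (C15 ketone)
Product: 23 bridged lactone methyl ester with the C15 methyl carbinol (OH β, methyl α)
Conditions: MeMgBr, CeCl3, THF, −78 °C
Reagents that add atoms: methylmagnesium bromide, C[Mg]Br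
Why: Organocerium addition, which is non-basic (no enolisation at C9) and at −78 °C takes the ketone ahead of the lactone and the ester, both of which sit on the quaternary C3. The α face of the C15 carbonyl points away from ring B while the β face is flanked by the axial hydrogens on C8 and C10, so the methyl group should enter from α and leave the hydroxyl β, cis to C8.

Step 16
Reactants: 23 bridged lactone methyl ester carbinol; 24 5-methylhexane-2,4-dione
Product: 26 des-prenyl spiro acyl triketone (ring A with C1H2, free C11 and C15 hydroxyls), via hydroxy triketo ester 25 (not isolated)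
Conditions: 24 (4 equiv), LiN(iPr)2 (8 equiv), THF, −78 to 0 °C; add 23, −78 °C to rt, then 50 °C; 1 M HCl
Reagents that add atoms: none
Why: The terminal carbanion of the diketone dianion is acylated by the strained lactone carbonyl (C1–C2) to give 25, whose central carbanion then closes onto the methyl ester (C4–C5) in a Dieckmann-type Claisen condensation driven by formation of the stabilised acyl trione anion. C3 keeps its configuration because the lactone carbonyl becomes C2 and the ester becomes C4; the excess dianion covers the C15 hydroxyl and the acidic product.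

Step 17
Reactants: 26 des-prenyl spiro acyl triketone
Product: 28 target, via monoprenyl trione 27 (not isolated)
Conditions: prenyl bromide (2.5 equiv), NaOMe (3 equiv), MeOH, −10 to 0 °C
Reagents that add atoms: prenyl bromide, CC(C)=CCBr
Why: Double C-alkylation of the triketone dianion at C1, the only enolisable ring carbon that is neither quaternary (C3) nor acyl-bearing and poorly nucleophilic (C5); it is the same gem-diprenylation that turns prenylated acylphloroglucinols into lupulone-type triones. Methoxide does not deprotonate the tertiary alcohols.

## Compound list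

1 | (S)-2-methylglycidol, [(2S)-2-methyloxiran-2-yl]methanol | OC[C@@]1(C)CO1 | starting material
2 | (R)-2-[(4-methoxybenzyloxy)methyl]-2-methyloxirane (same spatial arrangement as 1) | COc1ccc(COC[C@@]2(C)CO2)cc1 | intermediate
3 | di-tert-butyl malonate | CC(C)(C)OC(=O)CC(=O)OC(C)(C)C | starting material
4 | sodium enolate of di-tert-butyl 2-[(2R)-2-hydroxy-3-(4-methoxybenzyloxy)-2-methylpropyl]malonate | CC(C)(C)OC(=O)[C-](C[C@@](C)(O)COCc1ccc(OC)cc1)C(=O)OC(C)(C)C.[Na+] | intermediate
5 | di-tert-butyl 2-allyl-2-[(2R)-2-hydroxy-3-(4-methoxybenzyloxy)-2-methylpropyl]malonate | CC(C)(C)OC(=O)C(CC=C)(C[C@@](C)(O)COCc1ccc(OC)cc1)C(=O)OC(C)(C)C | intermediate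
6 | di-tert-butyl 2-allyl-2-[(2R)-3-(4-methoxybenzyloxy)-2-methyl-2-(triethylsilyloxy)propyl]malonate | CC(C)(C)OC(=O)C(CC=C)(C[C@@](C)(O[Si](CC)(CC)CC)COCc1ccc(OC)cc1)C(=O)OC(C)(C)C | intermediate
7 | di-tert-butyl 2-allyl-2-[(2R)-3-hydroxy-2-methyl-2-(triethylsilyloxy)propyl]malonate | CC(C)(C)OC(=O)C(CC=C)(C[C@@](C)(O[Si](CC)(CC)CC)CO)C(=O)OC(C)(C)C | intermediate
8 | di-tert-butyl 2-allyl-2-[(2R)-2-methyl-3-oxo-2-(triethylsilyloxy)propyl]malonate | CC(C)(C)OC(=O)C(CC=C)(C[C@@](C)(O[Si](CC)(CC)CC)C=O)C(=O)OC(C)(C)C | intermediate
9 | diethyl (phenylsulfonylmethyl)phosphonate | CCOP(=O)(CS(=O)(=O)c1ccccc1)OCC | starting material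
10 | di-tert-butyl 2-allyl-2-[(2R,3E)-2-methyl-4-(phenylsulfonyl)-2-(triethylsilyloxy)but-3-enyl]malonate | CC(C)(C)OC(=O)C(CC=C)(C[C@@](C)(O[Si](CC)(CC)CC)/C=C/S(=O)(=O)c1ccccc1)C(=O)OC(C)(C)C | intermediate
11 | ozonide of 10 (1,2,4-trioxolan-3-ylmethyl group in place of allyl) | CC(C)(C)OC(=O)C(CC1OCOO1)(C[C@@](C)(O[Si](CC)(CC)CC)/C=C/S(=O)(=O)c1ccccc1)C(=O)OC(C)(C)C | intermediate
12 | di-tert-butyl 2-[(2R,3E)-2-methyl-4-(phenylsulfonyl)-2-(triethylsilyloxy)but-3-enyl]-2-(2-oxoethyl)malonate | CC(C)(C)OC(=O)C(CC=O)(C[C@@](C)(O[Si](CC)(CC)CC)/C=C/S(=O)(=O)c1ccccc1)C(=O)OC(C)(C)C | intermediate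
13 | 2-bromoallyltrimethylsilane, (2-bromoprop-2-enyl)trimethylsilane | C=C(Br)C[Si](C)(C)C | starting material
14 | di-tert-butyl 2-[2-hydroxy-3-(trimethylsilylmethyl)but-3-enyl]-2-[(2R,3E)-2-methyl-4-(phenylsulfonyl)-2-(triethylsilyloxy)but-3-enyl]malonate, both C9 epimers | CC(C)(C)OC(=O)C(CC(O)C(=C)C[Si](C)(C)C)(C[C@@](C)(O[Si](CC)(CC)CC)/C=C/S(=O)(=O)c1ccccc1)C(=O)OC(C)(C)C | intermediate
15 | methyl carbonate of 14, both C9 epimers (cycloaddition precursor) | CC(C)(C)OC(=O)C(CC(OC(=O)OC)C(=C)C[Si](C)(C)C)(C[C@@](C)(O[Si](CC)(CC)CC)/C=C/S(=O)(=O)c1ccccc1)C(=O)OC(C)(C)C | intermediate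
16 | di-tert-butyl 4-methyl-1-methylidene-3-(phenylsulfonyl)-4-(triethylsilyloxy)octahydroindene-6,6-dicarboxylate; trans-fused, H9 α, H10 β, C11 methyl β, C11 silyloxy α, both C13 epimers | CC(C)(C)OC(=O)C1(C[C@@H]2[C@H](C(CC2=C)S(=O)(=O)c3ccccc3)[C@](C)(O[Si](CC)(CC)CC)C1)C(=O)OC(C)(C)C | intermediate
17 | di-tert-butyl 4-methyl-1-methylidene-4-(triethylsilyloxy)octahydroindene-6,6-dicarboxylate; trans-fused, H9 α, H10 β, C11 methyl β, C11 silyloxy α | CC(C)(C)OC(=O)C1(C[C@@H]2[C@H](CCC2=C)[C@](C)(O[Si](CC)(CC)CC)C1)C(=O)OC(C)(C)C | intermediate
18 | ozonide of 17 (spiro 1,2,4-trioxolane at C15) | CC(C)(C)OC(=O)C1(C[C@@H]2[C@H](CCC23OCOO3)[C@](C)(O[Si](CC)(CC)CC)C1)C(=O)OC(C)(C)C | intermediate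
19 | di-tert-butyl 4-methyl-1-oxo-4-(triethylsilyloxy)octahydroindene-6,6-dicarboxylate; C15 ketone, H9 α, H10 β | CC(C)(C)OC(=O)C1(C[C@@H]2[C@H](CCC2=O)[C@](C)(O[Si](CC)(CC)CC)C1)C(=O)OC(C)(C)C | intermediate
20 | 4-hydroxy-4-methyl-1-oxooctahydroindene-6,6-dicarboxylic acid; H9 α, H10 β, C11 hydroxyl α | OC(=O)C1(C[C@@H]2[C@H](CCC2=O)[C@](C)(O)C1)C(=O)O | intermediate
21 | bridged lactone acid: γ-lactone between the C11 oxygen and the α carboxyl on C3, β carboxylic acid on C3, C15 ketone, H9 α, H10 β | OC(=O)[C@]12C[C@@H]3[C@H](CCC3=O)[C@](C)(OC1=O)C2 | intermediate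
22 | methyl ester of 21 | COC(=O)[C@]12C[C@@H]3[C@H](CCC3=O)[C@](C)(OC1=O)C2 | intermediate
23 | bridged lactone methyl ester with C15 methyl carbinol (OH β, methyl α) | COC(=O)[C@]12C[C@@H]3[C@H](CC[C@]3(C)O)[C@](C)(OC1=O)C2 | intermediate
24 | 5-methylhexane-2,4-dione | CC(=O)CC(=O)C(C)C | starting material
25 | hydroxy triketo ester: C3 bearing β CO2Me and the α 6-methyl-1,3,5-trioxoheptyl chain; C11 and C15 methyl carbinols | COC(=O)[C@@]1(C(=O)CC(=O)CC(=O)C(C)C)C[C@@H]2[C@H](CC[C@]2(C)O)[C@](C)(O)C1 | intermediate
26 | des-prenyl spiro acyl triketone (target lacking both prenyl groups, C1H2) | CC(C)C(=O)C1=C(O)CC(=O)[C@@]2(C[C@@H]3[C@H](CC[C@]3(C)O)[C@](C)(O)C2)C1=O | intermediate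
27 | monoprenyl trione (one prenyl group on C1, either C1 epimer) | CC(C)=CCC1C(=O)[C@@]2(C[C@@H]3[C@H](CC[C@]3(C)O)[C@](C)(O)C2)C(=O)C(C(=O)C(C)C)=C1O | intermediate
28 | CNP0273836.6, gem-diprenyl spiro acyl triketone diol | CC(C)=CCC1(CC=C(C)C)C(=O)[C@@]2(C[C@@H]3[C@H](CC[C@]3(C)O)[C@](C)(O)C2)C(=O)C(C(=O)C(C)C)=C1O | target

## Step count and least certain steps

Total step count: 17. Longest linear sequence: 17 steps (1 to 28); 3, 9, 13 and 24 enter as single reagents.

**Step 10 (key step).** Conjugate addition at C10 is slowed by the neighbouring quaternary C11, which gives the palladium complex time to be lost through protodesilylation or diene formation. Discrimination between the two chairs (methyl or silyloxy axial) may also be incomplete, because a stereoelectronic preference for attack anti to the C–O bond opposes the steric preference; a cis-fused product is a third possible leak.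

**Step 8.** Oxidative addition of the hindered, silylmethyl-substituted vinyl bromide may be slow, and the vinyl metal may be lost by protonation or by loss of silicon before it reaches the β-branched aldehyde.
Fallback: the carbonate arm is built before any Michael acceptor is present, so that the hard vinyllithium can be used.
- 6 is cleaved with OsO4 (cat.)/NaIO4/2,6-lutidine to give the C9 aldehyde PMB ether F1.
- The vinyllithium from 13 (t-BuLi, Et2O, −78 °C) is added and the alkoxide trapped with methyl chloroformate to give the carbonate PMB ether F2.
- DDQ gives the primary alcohol F3.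
- Dess–Martin oxidation gives the C10 aldehyde F4.
- Olefination with 9 returns the route at 15.

**Step 15.** Facial selectivity at the C15 carbonyl may be poor or reversed: torsional preference for attack anti to the C9–H bond favours the β face and works against the steric argument. Attack on the lactone is a minor risk.
Fallback: oxygen, not carbon, is delivered to the open face.
- 22 is methylenated with Zn, CH2Br2 and TiCl4 to give the C15 methylidene lactone ester F5.
- Mukaiyama hydration (Mn(dpm)3, PhSiH3, O2) traps the planar C15 radical with oxygen on the face that the carbon nucleophile preferred, giving the opposite carbinol configuration and returning at 23.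

**Step 16.** The dianion may attack the methyl ester first, which would swap the roles of C2 and C4 and lead into the C3-epimeric series. The ring closure may also stall, so that the released C11 alkoxide reverses the acylation.
Fallback: the second carboxyl is kept as an inert carboxylate.
- 21 with excess MeMgBr/CeCl3 gives the lactone acid carbinol F6.
- Excess dianion of 24 can then open only the lactone, giving the hydroxy triketo acid F7.
- DCC/DMAP closes ring A by enol ester formation and O-to-C acyl shift, returning at 26.

**Step 17.** O-alkylation of the triketone enolates, methanolysis of the allylic bromide and incomplete second alkylation may compete.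
Fallback: palladium-catalysed Tsuji–Trost allylation of 26 (allyl acetate, Pd(PPh3)4), which is C-selective for soft trione anions, gives the gem-diallyl trione F8. Cross-metathesis with 2-methylbut-2-ene (second-generation Grubbs catalyst) then converts both allyl groups into prenyl groups and returns at 28.

## Further compounds

F1 | step 8 | di-tert-butyl 2-[(2R)-3-(4-methoxybenzyloxy)-2-methyl-2-(triethylsilyloxy)propyl]-2-(2-oxoethyl)malonate | CC(C)(C)OC(=O)C(CC=O)(C[C@@](C)(O[Si](CC)(CC)CC)COCc1ccc(OC)cc1)C(=O)OC(C)(C)C
F2 | step 8 | di-tert-butyl 2-[2-(methoxycarbonyloxy)-3-(trimethylsilylmethyl)but-3-enyl]-2-[(2R)-3-(4-methoxybenzyloxy)-2-methyl-2-(triethylsilyloxy)propyl]malonate, both C9 epimers | CC(C)(C)OC(=O)C(CC(OC(=O)OC)C(=C)C[Si](C)(C)C)(C[C@@](C)(O[Si](CC)(CC)CC)COCc1ccc(OC)cc1)C(=O)OC(C)(C)C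
F3 | step 8 | di-tert-butyl 2-[(2R)-3-hydroxy-2-methyl-2-(triethylsilyloxy)propyl]-2-[2-(methoxycarbonyloxy)-3-(trimethylsilylmethyl)but-3-enyl]malonate | CC(C)(C)OC(=O)C(CC(OC(=O)OC)C(=C)C[Si](C)(C)C)(C[C@@](C)(O[Si](CC)(CC)CC)CO)C(=O)OC(C)(C)C
F4 | step 8 | di-tert-butyl 2-[2-(methoxycarbonyloxy)-3-(trimethylsilylmethyl)but-3-enyl]-2-[(2R)-2-methyl-3-oxo-2-(triethylsilyloxy)propyl]malonate | CC(C)(C)OC(=O)C(CC(OC(=O)OC)C(=C)C[Si](C)(C)C)(C[C@@](C)(O[Si](CC)(CC)CC)C=O)C(=O)OC(C)(C)C
F5 | step 15 | bridged lactone methyl ester with C15 exocyclic methylene | COC(=O)[C@]12C[C@@H]3[C@H](CCC3=C)[C@](C)(OC1=O)C2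
F6 | step 16 | bridged lactone acid with C15 methyl carbinol (OH β) | OC(=O)[C@]12C[C@@H]3[C@H](CC[C@]3(C)O)[C@](C)(OC1=O)C2
F7 | step 16 | hydroxy triketo acid (free acid of 25) | OC(=O)[C@@]1(C(=O)CC(=O)CC(=O)C(C)C)C[C@@H]2[C@H](CC[C@]2(C)O)[C@](C)(O)C1
F8 | step 17 | gem-diallyl spiro acyl triketone | C=CCC1(CC=C)C(=O)[C@@]2(C[C@@H]3[C@H](CC[C@]3(C)O)[C@](C)(O)C2)C(=O)C(C(=O)C(C)C)=C1O
A1 | alternative 1 | (S)-(bromomethyl)dimethyl[(1-methylcyclopent-2-en-1-yl)oxy]silane | C[Si](C)(CBr)O[C@]1(C)C=CCC1
A2 | alternative 1 | cis-fused oxasilolane of ring C (C15–O–SiMe2–C8H2 bridging C15 and C9) with the C10 nitrile trans to C8 | C[Si]1(C)C[C@@H]2[C@H](CC[C@]2(C)O1)C#N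
A3 | alternative 2 | bridged lactone methyl ester with C15 methyl carbinol (identical with 23) | COC(=O)[C@]12C[C@@H]3[C@H](CC[C@]3(C)O)[C@](C)(OC1=O)C2
A4 | alternative 2 | des-prenyl spiro acyl triketone (identical with 26) | CC(C)C(=O)C1=C(O)CC(=O)[C@@]2(C[C@@H]3[C@H](CC[C@]3(C)O)[C@](C)(O)C2)C1=O
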